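Numbering is that of labdane (ring A = C1–C5, C10; ring B = C5–C10; C4 carries the two methyls, C10 the methyl C20, C8 the carbon C17, C9 the side chain C11–C16).
Target diacetate ⇐ labd-7-ene-15,17-diol ⇐ C7=C8 enol triflate of a 9-alkyl-8-ketone (methoxycarbonylation brings in C17) ⇐ aldol condensation at C9 of a bicyclic 6-en-8-one with a C5 aldehyde from methyl hydrogen (R)-3-methylglutarate (C13 from the pool), then hydrogenation from the alpha face (C9).
Rings A and B ⇐ formal [3+3] annulation of (1R,5R)-verbenone with allyltrimethylsilane: conjugate allylation forms C10–C1, opening of the cyclobutane gives the C4 cation, cation–olefin closure forms C3–C4.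
Enabling feature: the four-membered ring of verbenone (pinane C1, C5, C6, C7), whose C1–C6 bond lies alpha,beta to the C2 carbonyl and is a latent tertiary cation; verbenone supplies ring B, C4 with both methyls, C20 and the C5 stereocentre, which relays C10 and then C9.
Ring order: ring B (bought, inside the bicycle) → ring A (step 1) → side chain, then C7=C8 and C17.

Key step: step 1

Assumption: (1R,5R)-(+)-verbenone is taken as a purchasable terpene (it is also the allylic oxidation product of (+)-alpha-pinene); its enantiomeric purity is carried into the product.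

Step 1
Reactants: 1 (1R,5R)-(+)-verbenone; 2 allyltrimethylsilane
Product: 4 (4aS,8aS)-7-chloro-5,5,8a-trimethyloctahydronaphthalen-2(1H)-one (trans-fused, C7 epimers; C7 is labdane C2), via 4-allyl-4-methylnopinone 3 (not isolated)
Conditions: 2 (1.5 equiv), TiCl4 (2.2 equiv), CH2Cl2, −78 °C; then i-PrOH (1.0 equiv), −78 → 0 °C; aq. NaHCO3
Reagents that add atoms: titanium tetrachloride, Cl[Ti](Cl)(Cl)Cl
Why: Proposed new method: a one-flask conjugate-allylation/strain-release cation–olefin [3+3] annulation, whose closest known types are the Hosomi–Sakurai conjugate allylation of beta,beta-disubstituted enones, the acid cleavage of nopinone-type cyclobutanes to tertiary cations (as in the acid-promoted annulation of verbenol with resorcinols) and Lewis-acid additions of tertiary carbocations to alkenes with chloride transfer. TiCl4-activated 1 should be allylated by 2 at C10 from the face opposite the CMe2 bridge, so the new quaternary centre C10 is set by the bicyclic skeleton relative to the bought bridgehead C5 (C1 trans to C4, methyl cis to C4). Protonation of the titanium enolate gives ketone 3, whose TiCl4 complex is a push–pull cyclobutane: heterolysis of the bond between the alpha-carbonyl bridgehead (C7) and the CMe2 carbon (C4) releases the ring strain and gives a tertiary C4 cation and a titanium enolate. The terminal alkene carbon C3 captures this cation in a 6-endo-trig closure (chair, C4 and C1 both equatorial on ring B) that can only give the trans-fused ring A, and chloride from titanium ends the cyclization at C2 (epimer mixture, removed in step 2). The step needs conjugate addition to precede ring opening (secured by running the allylation at −78 °C before the proton source is added) and cyclization to beat proton loss from the C4 cation (elimination and chloride capture at C4 are reversible under HCl/TiCl4, the ring closure is not). The monosubstituted alkene is inert to the titanium-bound ketone, so carbonyl allylation should not compete.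

Step 2
Reactants: 4 (4aS,8aS)-7-chloro-5,5,8a-trimethyloctahydronaphthalen-2(1H)-one
Product: 5 (4aS,8aR)-5,5,8a-trimethyloctahydronaphthalen-2(1H)-one (trans-fused)
Conditions: Bu3SnH, AIBN (cat.), toluene, 110 °C
Reagents that add atoms: none
Why: Radical-chain hydrodechlorination with tin hydride leaves the ketone untouched and converges both C2 epimers on one decalone; no stereocentre is created.

Step 3
Reactants: 5 (4aS,8aR)-5,5,8a-trimethyloctahydronaphthalen-2(1H)-one
Product: 6 (4aS,8aR)-5,5,8a-trimethyl-4a,5,6,7,8,8a-hexahydronaphthalen-2(1H)-one (labdane C6=C7 enone)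
Conditions: IBX (1.5 equiv), DMSO/fluorobenzene, 70 °C
Reagents that add atoms: none
Why: IBX dehydrogenation of the ketone can only introduce the C6=C7 double bond because C10 is quaternary, so the regiochemistry is forced and a second dehydrogenation is excluded; no stereocentre is affected.

Step 4
Reactants: 7 methyl hydrogen (R)-3-methylglutarate
Product: 8 1-tert-butyl 5-methyl (3S)-3-methylpentanedioate
Conditions: t-BuOC(=NH)CCl3, CH2Cl2/cyclohexane, 25 °C
Reagents that add atoms: tert-butyl 2,2,2-trichloroacetimidate, CC(C)(C)OC(=N)C(Cl)(Cl)Cl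
Why: tert-Butylation of the carboxylic acid with the trichloroacetimidate differentiates the two carboxyl termini without touching the stereocentre (its descriptor changes to S only because the priorities change).

Step 5
Reactants: 8 1-tert-butyl 5-methyl (3S)-3-methylpentanedioate
Product: 9 tert-butyl (3S)-3-methyl-5-oxopentanoate
Conditions: i-Bu2AlH (1.05 equiv), toluene, −78 °C; MeOH, then aq. potassium sodium tartrate
Reagents that add atoms: none
Why: Half-reduction of the methyl ester with i-Bu2AlH at −78 °C should stop at the aluminium hemiacetal, which gives the aldehyde on work-up, while the hindered tert-butyl ester is inert at this temperature; the stereocentre is not enolizable.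

Step 6
Reactants: 6 (4aS,8aR)-5,5,8a-trimethyl-4a,5,6,7,8,8a-hexahydronaphthalen-2(1H)-one; 9 tert-butyl (3S)-3-methyl-5-oxopentanoate
Product: 10 tert-butyl (13S)-11-hydroxy-8-oxo-17-norlabd-6-en-15-oate (C9/C11 diastereomer mixture)
Conditions: LiN(i-Pr)2, THF, −78 °C; then 9, −78 °C; aq. NH4Cl
Reagents that add atoms: none
Why: Kinetic deprotonation of the enone takes place at the only alpha-prime position (C9) and the lithium enolate undergoes a directed aldol addition to the aldehyde; the new C9 and C11 centres form as a mixture that is erased in step 7.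

Step 7
Reactants: 10 tert-butyl (13S)-11-hydroxy-8-oxo-17-norlabd-6-en-15-oate
Product: 12 tert-butyl (13S)-8-oxo-17-norlabda-6,9(11)-dien-15-oate (E/Z mixture), via mesylate 11 (not isolated)
Conditions: MsCl, Et3N, CH2Cl2, 0 °C; then DBU, 25 °C
Reagents that add atoms: none
Why: Mesylation and E1cB elimination complete the aldol condensation to the cross-conjugated 9(11)-alkylidene enone, removing the C9 and C11 stereocentres.

Step 8
Reactants: 12 tert-butyl (13S)-8-oxo-17-norlabda-6,9(11)-dien-15-oate
Product: 13 tert-butyl (13S)-8-oxo-17-norlabdan-15-oate (5alpha-H, 9alpha-H, 10beta-CH3)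
Conditions: H2 (3 atm), Pd/C, EtOAc, 25 °C
Reagents that add atoms: none
Why: Heterogeneous hydrogenation saturates both enone C=C bonds, and hydrogen should reach the exocyclic C9=C11 bond from the alpha face, anti to the axial C10 methyl, which sets 9alpha-H (side chain equatorial, also the expected thermodynamic preference at this enolizable centre).

Step 9
Reactants: 13 tert-butyl (13S)-8-oxo-17-norlabdan-15-oate
Product: 14 tert-butyl (13S)-8-(trifluoromethylsulfonyloxy)-17-norlabd-7-en-15-oate
Conditions: KN(SiMe3)2, THF, −78 °C; then PhNTf2, −78 → 0 °C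
Reagents that add atoms: N-phenylbis(trifluoromethanesulfonimide), FC(F)(F)S(=O)(=O)N(c1ccccc1)S(=O)(=O)C(F)(F)F
Why: Kinetic enolization with the bulky amide removes a proton from the C7 methylene and not from the hindered C9 methine, and O-sulfonylation gives the C7=C8 enol triflate (kinetic enol triflate formation); C9 keeps its configuration because its proton is not removed.

Step 10
Reactants: 14 tert-butyl (13S)-8-(trifluoromethylsulfonyloxy)-17-norlabd-7-en-15-oate
Product: 15 15-tert-butyl 17-methyl (13S)-labd-7-ene-15,17-dioate
Conditions: Pd(OAc)2 (5 mol %), dppp, CO (1 atm), MeOH, Et3N, DMF, 60 °C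
Reagents that add atoms: carbon monoxide, [C-]#[O+]; methanol, CO
Why: Palladium-catalysed methoxycarbonylation of the vinyl triflate (oxidative addition to zerovalent palladium, CO insertion, methanolysis) installs C17 at the ester level with the C7=C8 double bond fixed in place.

Step 11
Reactants: 15 15-tert-butyl 17-methyl (13S)-labd-7-ene-15,17-dioate
Product: 16 (13S)-labd-7-ene-15,17-diol
Conditions: i-Bu2AlH (6 equiv), CH2Cl2, −78 → 25 °C; aq. potassium sodium tartrate
Reagents that add atoms: none
Why: Excess i-Bu2AlH reduces the conjugated methyl ester in the 1,2-sense to the allylic alcohol and, on warming, the tert-butyl ester to the primary alcohol, without touching the alkene or any stereocentre.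

Step 12
Reactants: 16 (13S)-labd-7-ene-15,17-diol
Product: 17 (13S)-labd-7-ene-15,17-diyl diacetate (5S,9R,10S,13S)
Conditions: Ac2O, pyridine, DMAP (cat.), CH2Cl2, 25 °C
Reagents that add atoms: acetic anhydride, CC(=O)OC(C)=O
Why: DMAP-catalysed acetylation esterifies both primary alcohols to give the target diacetate.

Compound list
1 | (1R,5R)-(+)-verbenone, (1R,5R)-4,6,6-trimethylbicyclo[3.1.1]hept-3-en-2-one | CC1=CC(=O)[C@@H]2C[C@H]1C2(C)C | starting material
2 | allyltrimethylsilane | C=CC[Si](C)(C)C | starting material
3 | (1R,4R,5R)-4-allyl-4,6,6-trimethylbicyclo[3.1.1]heptan-2-one (4-allyl-4-methylnopinone, allyl anti to the CMe2 bridge) | C=CC[C@]1(C)CC(=O)[C@@H]2C[C@H]1C2(C)C | intermediate (not isolated)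
4 | (4aS,8aS)-7-chloro-5,5,8a-trimethyloctahydronaphthalen-2(1H)-one (trans-fused, C7 epimers) | O=C1CC[C@H]2C(C)(C)CC(Cl)C[C@]2(C)C1 | intermediate
5 | (4aS,8aR)-5,5,8a-trimethyloctahydronaphthalen-2(1H)-one (trans-fused) | O=C1CC[C@H]2C(C)(C)CCC[C@]2(C)C1 | intermediate
6 | (4aS,8aR)-5,5,8a-trimethyl-4a,5,6,7,8,8a-hexahydronaphthalen-2(1H)-one | O=C1C=C[C@H]2C(C)(C)CCC[C@]2(C)C1 | intermediate
7 | methyl hydrogen (R)-3-methylglutarate, (3R)-5-methoxy-3-methyl-5-oxopentanoic acid | COC(=O)C[C@H](C)CC(=O)O | starting material
8 | 1-tert-butyl 5-methyl (3S)-3-methylpentanedioate | COC(=O)C[C@H](C)CC(=O)OC(C)(C)C | intermediate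
9 | tert-butyl (3S)-3-methyl-5-oxopentanoate | CC(C)(C)OC(=O)C[C@@H](C)CC=O | intermediate
10 | tert-butyl (13S)-11-hydroxy-8-oxo-17-norlabd-6-en-15-oate (5alpha-H, 10beta-CH3; C9/C11 mixture) | CC(C)(C)OC(=O)C[C@@H](C)CC(O)C1C(=O)C=C[C@H]2C(C)(C)CCC[C@]12C | intermediate
11 | tert-butyl (13S)-11-(methylsulfonyloxy)-8-oxo-17-norlabd-6-en-15-oate (C9/C11 mixture) | CC(C)(C)OC(=O)C[C@@H](C)CC(OS(C)(=O)=O)C1C(=O)C=C[C@H]2C(C)(C)CCC[C@]12C | intermediate (not isolated)
12 | tert-butyl (13S)-8-oxo-17-norlabda-6,9(11)-dien-15-oate (E/Z mixture) | CC(C)(C)OC(=O)C[C@@H](C)CC=C1C(=O)C=C[C@H]2C(C)(C)CCC[C@]12C | intermediate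
13 | tert-butyl (13S)-8-oxo-17-norlabdan-15-oate (5alpha-H, 9alpha-H, 10beta-CH3) | CC(C)(C)OC(=O)C[C@@H](C)CC[C@H]1C(=O)CC[C@H]2C(C)(C)CCC[C@]12C | intermediate
14 | tert-butyl (13S)-8-(trifluoromethylsulfonyloxy)-17-norlabd-7-en-15-oate | CC(C)(C)OC(=O)C[C@@H](C)CC[C@H]1C(OS(=O)(=O)C(F)(F)F)=CC[C@H]2C(C)(C)CCC[C@]12C | intermediate
15 | 15-tert-butyl 17-methyl (13S)-labd-7-ene-15,17-dioate | CC(C)(C)OC(=O)C[C@@H](C)CC[C@H]1C(C(=O)OC)=CC[C@H]2C(C)(C)CCC[C@]12C | intermediate
16 | (13S)-labd-7-ene-15,17-diol | OCC[C@@H](C)CC[C@H]1C(CO)=CC[C@H]2C(C)(C)CCC[C@]12C | intermediate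
17 | (5S,9R,10S,13S)-labd-7-ene-15,17-diyl diacetate | CC(=O)OCC[C@@H](C)CC[C@H]1C(COC(C)=O)=CC[C@H]2C(C)(C)CCC[C@]12C | target

Total step count: 12. Longest linear sequence: 10 steps (steps 1–3 and 6–12, from 1 to 17); the aldehyde 9 is made in a two-step branch (steps 4 and 5).

Steps most likely to fail

Step 1 (proposed new method). The Lewis acid may open the cyclobutane of 1 before the conjugate allylation has taken place, which would lose the facial control at C10. The C4 cation may also lose a proton or take a 1,2-hydride shift from C5 instead of closing ring A. The fallback sets out from 1 and separates the three events with known reaction types. Copper-mediated conjugate addition of CH2=CHCH2MgBr (CuBr·SMe2, Me3SiCl, THF, −78 °C, acidic work-up), anti to the CMe2 bridge, gives 3 as an isolated compound. Hydrogen chloride in acetic acid cleaves the cyclobutane to the tertiary chloride (3R,4R)-3-allyl-4-(2-chloropropan-2-yl)-3-methylcyclohexan-1-one F1. SnCl4 in CH2Cl2 at −78 °C then ionizes the tertiary chloride and closes ring A by carbocation–alkene addition with chloride return, which comes back to the route at 4.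

Step 8. Facial selectivity at C9 may be poor, or saturation of the hindered exocyclic alkene incomplete. The fallback sets out from 12 and replaces kinetic face selection by thermodynamic control. Conjugate reduction of both enone units with [(Ph3P)CuH]6 (benzene, 25 °C) gives, after protonation of the copper enolates, the ketone as a C9 mixture containing tert-butyl (13S)-8-oxo-17-nor-9-epi-labdan-15-oate F2. Equilibration through the C9 enolate (DBU, toluene, 80 °C) should move the side chain into the equatorial position and comes back to the route at 13.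

Step 9. Regiocontrol in the enolization (C9 against C7) may be lost, or C9 may epimerize through the enolate. The fallback sets out from 13 and brings in C17 without an enolate. Corey–Chaykovsky methylenation (trimethylsulfonium iodide, KOt-Bu, DMSO/THF) converts the ketone into the spiro-epoxide tert-butyl (13S)-8,17-epoxylabdan-15-oate F3. Epoxide-to-allylic-alcohol isomerization with Al(Oi-Pr)3 (toluene, 110 °C), which removes a proton from the C7 methylene rather than the C9 methine, gives tert-butyl (13S)-17-hydroxylabd-7-en-15-oate F4. Reduction of the tert-butyl ester with i-Bu2AlH comes back to the route at 16.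

Further compounds
F1 | step 1 | (3R,4R)-3-allyl-4-(2-chloropropan-2-yl)-3-methylcyclohexan-1-one | C=CC[C@]1(C)CC(=O)CC[C@H]1C(C)(C)Cl
F2 | step 8 | tert-butyl (13S)-8-oxo-17-nor-9-epi-labdan-15-oate | CC(C)(C)OC(=O)C[C@@H](C)CC[C@@H]1C(=O)CC[C@H]2C(C)(C)CCC[C@]12C
F3 | step 9 | tert-butyl (13S)-8,17-epoxylabdan-15-oate (C8 epimers) | CC(C)(C)OC(=O)C[C@@H](C)CC[C@H]1C2(CO2)CC[C@H]3C(C)(C)CCC[C@]13C
F4 | step 9 | tert-butyl (13S)-17-hydroxylabd-7-en-15-oate | CC(C)(C)OC(=O)C[C@@H](C)CC[C@H]1C(CO)=CC[C@H]2C(C)(C)CCC[C@]12C
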